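Readings and results were generated by integration on assumed constants; the scatter is artificial.

Between 0.208 d and 0.417 d, starting material in the teal run, which is this same flask followed so far, shrinks at a fractional rate of 5.91 d⁻¹. Single ring, between 0.833 d and 8.00 d, shrinks at 0.0323 d⁻¹, so starting material goes 183 times faster. The books can therefore be kept in two stages: a fast one that shares out the charge and a slow one that moves single ring on. The slower figure, the tail rate, is the fraction of single ring lost per day, taken as first order.

| flask | starting material | remark | time |
|---|---|---|---|
| teal | 0.050 M | the very flask that is asked about, followed so far |  |
| flask | 0.050 M |  | 15 d |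

- teal (time / d: single ring / %, starting material / %): 0.208: 46.5, 17.9; 0.417: 56.7, 5.2; 0.833: 60.0, 0.8; 1.67: 58.5, 0; 4.00: 54.9, 0.4; 8.00: 47.6, 0

(readings scatter by 0.3 percentage points)

- percent here means starting material units held: one open dimer or ring dimer counts as two
- percent here means starting material units held: one open trimer counts as three
- what was read earlier has a scatter of 0.3 percentage points, one standard deviation
- reactions considered so far: open dimer -> ring dimer; 2 starting material -> open dimer; single ring -> over-reaction product; starting material -> single ring; starting material + open dimer -> open trimer

* the best time, 15 d at the latest, for single ring
* the amount of single ring, in percent of the starting material charged, at that time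
* earliest time at which at least nineteen twentieths of that best amount are there, in d
* latest time at which they still are, in d

The ledger of this flask, as reckoned here, closes at 8.00 d, when starting material reads 0%. Single ring holds 47.6%. Carried back to the start at the tail rate, that reading gives a gross ring share, the selectivity of the fast stage, of 61.6%, so 14 percentage points is booked to over-reaction product, which was never read. The remaining 38.4% is booked to the path through open dimer, which leads on to open trimer and ring dimer. Single ring at 15 d is reckoned at 38.0%, less than the 60.0% read at 0.833 d, so the best lies early, near that reading.

The forecast, which says of single ring that “it decays slowly”, sets the best at 0.95 d with 59.9% and the window from 0.43 d to 2.6 d. Its effective yield of about 61.8 percent stands against 61.6% here.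

The flask peaks at 0.893 d with 60.1% of single ring, and the window runs from 0.436 d to 2.61 d.

open dimer → ring dimer (k = 1.30 × 10⁻⁵ s⁻¹); 2 starting material → open dimer (k = 5.60 × 10⁻⁴ M⁻¹ s⁻¹); single ring → over-reaction product (k = 3.90 × 10⁻⁷ s⁻¹); starting material → single ring (k = 5.90 × 10⁻⁵ s⁻¹); starting material + open dimer → open trimer (k = 0.0170 M⁻¹ s⁻¹) By 0.893 d starting material, down to 0.397%, had fed single ring and open trimer, which stood at 36.5%. After 1.50 d, with starting material at 0.0172%, open trimer stayed at 36.5% while single ring passed to over-reaction product, reaching 37.6% and 24.4% at 15.0 d. Over 15 d the tail rate makes 0.623 of over-reaction product per unit of single ring left, which gives 23.4% in this flask. The neighbour flask with 0.020 M of starting material ends with 48.3% of single ring, which gives 30.1% by this factor, and it holds 31.3% of over-reaction product.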